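The synthesis rests on cutting the bond between C3 of the lactone (ring B: O1, C2, C3, C4, C5) and the benzylic CH2 of the guaiacyl ring A. The key step exploits the vicinal trans pair C3/C4 of ring B, traced back to the flat C3=C4 double bond of an achiral 4-(3,4,5-trimethoxybenzyl)butenolide. In one pot a chiral copper hydride delivers hydride to C4 and the C3 enolate is held as a silyl ketene acetal. Fluoride then releases it onto O-benzylvanillyl bromide, whose benzylic carbon is activated by the para oxygen of ring A; attack anti to the C4 substituent sets C3. Negishi coupling supplies the butenolide; hydrogenolysis frees the phenol.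

Key step: step 3

Assumption: the (S) hand of p-tol-BINAP is taken to deliver hydride to the face of C4 that gives the R centre (both hands are commercial, and the antipode would be used if the sense of induction is the reverse); intermediate 7 is drawn as the mono(enoxy)silane, and a bis(enoxy)silane formed through the second Si–H bond would react in the same way.

Step 1
Reactants: 1 3,4,5-trimethoxybenzyl chloride; 2 4-bromofuran-2(5H)-one
Product: 4 4-(3,4,5-trimethoxybenzyl)furan-2(5H)-one, via benzylzinc chloride 3 (not isolated)
Conditions: 1, Zn dust, LiCl, THF, 25 °C; then 2, Pd(OAc)2 (2 mol%), SPhos (4 mol%), THF, 25 °C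
Reagents that add atoms: zinc, [Zn] (stays only in 3)
Why: LiCl-assisted zinc insertion into the benzylic C–Cl bond gives a non-basic organozinc that should undergo Negishi cross-coupling at the activated vinylogous acyl bromide C4–Br of 2 without deprotonating C5–H or moving the ring double bond; no stereocentre is formed.

Step 2
Reactants: 5 4-benzyloxy-3-methoxybenzyl alcohol
Product: 6 4-benzyloxy-3-methoxybenzyl bromide
Conditions: PBr3 (0.4 equiv), Et2O, 0 °C; aqueous wash, used without chromatography
Reagents that add atoms: phosphorus tribromide, BrP(Br)Br
Why: Alcohol-to-bromide substitution with PBr3 (SN2 on the phosphite ester) should be fast at this electron-rich benzylic carbon and leaves both aryl ethers untouched; no stereocentre is involved.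

Step 3
Reactants: 4 4-(3,4,5-trimethoxybenzyl)furan-2(5H)-one; 6 4-benzyloxy-3-methoxybenzyl bromide
Product: 8 (3R,4R)-3-(4-benzyloxy-3-methoxybenzyl)-4-(3,4,5-trimethoxybenzyl)dihydrofuran-2(3H)-one, via silyl ketene acetal 7 (not isolated)
Conditions: CuCl (5 mol%), NaOtBu (5 mol%), (S)-p-tol-BINAP (5 mol%), Ph2SiH2 (1.0 equiv), toluene, 0 °C to rt; then 6 (1.2 equiv), tetrabutylammonium difluorotriphenylsilicate (TBAT, 1.2 equiv), CH2Cl2, rt
Reagents that add atoms: diphenylsilane, [SiH2](c1ccccc1)c1ccccc1 (silicon stays only in 7; 8 keeps one hydrogen at C4)
Why: Proposed new method: the bisphosphine-ligated monovalent copper hydride, formed from CuOtBu and Ph2SiH2, adds hydride to C4 of the C3=C4 double bond of 4, sigma-bond metathesis of the resulting copper enolate with Si–H releases silyl ketene acetal 7 and regenerates the hydride, and fluoride from TBAT then unmasks the enolate, whose C3 displaces bromide from the benzylic carbon of 6 in an SN2 reaction. The closest known reaction types are the copper-catalysed asymmetric conjugate reduction of beta-substituted butenolides, which is normally ended by protonation, and the one-pot asymmetric conjugate reduction/TBAT-promoted alkylation of beta-substituted cyclopentenones; what is untested is their merger on a lactone, where turnover must proceed without an alcohol. No ring is closed. C4 (R) is set by the chiral ligand, which leaves only one face of the planar butenolide open to Cu–H, and C3 (R) is set by the substrate, since the bromide approaches the flat enolate anti to the C4 benzyl group and so gives the trans lactone. The step needs 1,4- over 1,2-reduction (soft copper hydride against a poorly electrophilic lactone carbonyl), no Michael self-condensation (the acceptor carbon C4 of 4 already bears two carbon substituents and 4 is consumed before fluoride is added) and C-monoalkylation (soft benzylic bromide activated by the para oxygen of ring A, tertiary C3–H of 8 slow to re-enolise). A minor cis epimer would converge on 8 under mild base because C3 stays epimerisable and trans is the more stable arrangement.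

Step 4
Reactants: 8 (3R,4R)-3-(4-benzyloxy-3-methoxybenzyl)-4-(3,4,5-trimethoxybenzyl)dihydrofuran-2(3H)-one
Product: 9 (3R,4R)-3-(4-hydroxy-3-methoxybenzyl)-4-(3,4,5-trimethoxybenzyl)dihydrofuran-2(3H)-one
Conditions: H2 (1 atm), Pd/C, EtOAc–EtOH, rt
Reagents that add atoms: none
Why: Catalytic hydrogenolysis of the aryl benzyl ether under neutral conditions should free the ring A phenol while the lactone, the methyl ethers and the C3/C4 stereocentres stay intact.

Compound list
1 | 3,4,5-trimethoxybenzyl chloride | COc1cc(CCl)cc(OC)c1OC | starting material
2 | 4-bromofuran-2(5H)-one | O=C1C=C(Br)CO1 | starting material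
3 | (3,4,5-trimethoxybenzyl)zinc chloride, LiCl-solvated THF solution | COc1cc(C[Zn]Cl)cc(OC)c1OC | intermediate
4 | 4-(3,4,5-trimethoxybenzyl)furan-2(5H)-one (achiral butenolide) | COc1cc(CC2=CC(=O)OC2)cc(OC)c1OC | intermediate
5 | 4-benzyloxy-3-methoxybenzyl alcohol | COc1cc(CO)ccc1OCc1ccccc1 | starting material
6 | 4-benzyloxy-3-methoxybenzyl bromide | COc1cc(CBr)ccc1OCc1ccccc1 | intermediate
7 | (R)-{[4-(3,4,5-trimethoxybenzyl)-4,5-dihydrofuran-2-yl]oxy}diphenylsilane (silyl ketene acetal) | C1=C(O[SiH](c2ccccc2)c2ccccc2)OC[C@@H]1Cc1cc(OC)c(OC)c(OC)c1 | intermediate
8 | (3R,4R)-3-(4-benzyloxy-3-methoxybenzyl)-4-(3,4,5-trimethoxybenzyl)dihydrofuran-2(3H)-one (trans) | COc1cc(C[C@H]2C(=O)OC[C@@H]2Cc2cc(OC)c(OC)c(OC)c2)ccc1OCc1ccccc1 | intermediate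
9 | (3R,4R)-3-(4-hydroxy-3-methoxybenzyl)-4-(3,4,5-trimethoxybenzyl)dihydrofuran-2(3H)-one (trans) | COc1cc(C[C@H]2C(=O)OC[C@@H]2Cc2cc(OC)c(OC)c(OC)c2)ccc1O | target

Total step count: 4. Longest linear sequence: 3 steps (step 1 or step 2, then step 3, then step 4).

Steps most likely to fail

Step 3. Catalyst turnover may stall without a proton source, the enolate may self-condense, facial selectivity may erode, or fluoride may attack the bromide before the enolate does. The fallback uses known chemistry and sets out from 4. The conjugate reduction would be run in its established protonative mode (CuCl2·2H2O, NaOtBu, (S)-p-tol-BINAP, PMHS, t-BuOH, toluene) to isolate (R)-4-(3,4,5-trimethoxybenzyl)dihydrofuran-2(3H)-one F1. Its lithium enolate (LiN(SiMe3)2, THF, −78 °C) would then be alkylated with 6 anti to the C4 substituent, which comes back to the route at 8.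

Step 1. The benzylic organozinc may homocouple, the ring double bond may migrate toward the arene, or the bromobutenolide may decompose under the coupling conditions. The fallback sets out from 2. Palladium-catalysed stannylation ((Bu3Sn)2, Pd(PPh3)4, toluene, heat) would give 4-(tributylstannyl)furan-2(5H)-one F2. A Stille coupling of F2 with chloride 1 as the electrophile (Pd(PPh3)4, THF, heat) comes back to the route at 4. The polarity of the two partners is reversed, so no benzylic organometal is needed.

Step 2. The electron-rich benzylic bromide may self-alkylate (Friedel–Crafts oligomerisation) or hydrolyse during isolation or storage. The fallback sets out from 5. MnO2 oxidation (CH2Cl2, rt) would give the shelf-stable electrophile 4-benzyloxy-3-methoxybenzaldehyde F3. Aldol addition of the lithium enolate of lactone F1 (made from 4 as described for step 3; LiN(SiMe3)2, THF, −78 °C) to F3 would give the trans aldol adduct (3S,4R)-3-[(4-benzyloxy-3-methoxyphenyl)(hydroxy)methyl]-4-(3,4,5-trimethoxybenzyl)dihydrofuran-2(3H)-one F4 as a mixture of carbinol epimers. One hydrogenolysis (H2, Pd/C, EtOH–AcOH) would then remove both the benzylic hydroxyl group and the O-benzyl group, coming back to the route at 9.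

Further compounds
F1 | step 3 | (R)-4-(3,4,5-trimethoxybenzyl)dihydrofuran-2(3H)-one | O=C1C[C@@H](Cc2cc(OC)c(OC)c(OC)c2)CO1
F2 | step 1 | 4-(tributylstannyl)furan-2(5H)-one | CCCC[Sn](CCCC)(CCCC)C1=CC(=O)OC1
F3 | step 2 | 4-benzyloxy-3-methoxybenzaldehyde | COc1cc(C=O)ccc1OCc1ccccc1
F4 | step 2 | (3S,4R)-3-[(4-benzyloxy-3-methoxyphenyl)(hydroxy)methyl]-4-(3,4,5-trimethoxybenzyl)dihydrofuran-2(3H)-one, both carbinol epimers | COc1cc(C(O)[C@H]2C(=O)OC[C@@H]2Cc2cc(OC)c(OC)c(OC)c2)ccc1OCc1ccccc1
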